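**Assumption:** the target has no stereocentre and is achiral. I read "single enantiomer" as the single all-E (2E,6E,10E,14E,18E) geometric isomer drawn.

## Retrosynthetic overview
1. The only ring, the quinone, is built last and de novo. Target ⇐ (desilylation/Ag2O) hexasubstituted hydroquinone ⇐ Moore 4π-opening/6π-closure of a 4-alkenylcyclobutenone. No aryl(quinone)–prenyl bond is ever formed.
2. OH and OMe are told apart on the four-membered ring. In the squarate adduct only C3-OMe is a vinylogous ester, so only it is cleaved, and C3 ends up next to the C=O that is flanked by C-CH3.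
3. Cyclobutenone ⇐ dimethyl squarate (both C=O, C-OMe, C-OH) + a C33 2-lithioalk-2-ene (C-CH3 and C-hexaprenyl), generated from a vinylstannane.
4. C33 stannane ⇐ farnesylbarium + ω-bromo C18 stannane (α,α′ allyl–allyl coupling). C18 ⇐ 12-hydroxyfarnesyl acetate + (Z)-1,2-bis(trimethylstannyl)propene (site-selective allyl Stille).
5. Four E-alkenes come from two molecules of (E,E)-farnesol and the fifth from E-selective SeO2 oxidation. All later C–C couplings retain alkene geometry.

## Route

**Step 1**
Reactants: 1 (2E,6E)-farnesol
Product: 2 (2E,6E)-farnesyl acetate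
Conditions: Ac2O, pyridine, DMAP (cat.), CH2Cl2, 0 °C → rt
Reagents that add atoms: acetic anhydride, CC(=O)OC(C)=O
Why: DMAP-catalysed O-acylation; the acetate deactivates the C2=C3 alkene toward SeO2 and later serves as the Pd leaving group, so it is not a wasted protecting group.

**Step 2**
Reactants: 2
Product: 3 (2E,6E,10E)-12-hydroxyfarnesyl acetate
Conditions: SeO2 (0.1 equiv), t-BuOOH (3.5 equiv), salicylic acid (0.1 equiv), CH2Cl2, 0 °C → rt; then NaBH4, MeOH, 0 °C (returns over-oxidised enal)
Reagents that add atoms: selenium dioxide O=[Se]=O (O transfer) with tert-butyl hydroperoxide CC(C)(C)OO (terminal oxidant)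
Why: Sharpless-type catalytic SeO2 allylic oxidation (ene, then [2,3]-shift) attacks the most electron-rich terminal isopropylidene and hydroxylates only its (E)-methyl, which sets the fifth E-trisubstituted alkene.

**Step 3**
Reactants: 4 propyne; 5 hexamethylditin
Product: 6 (Z)-1,2-bis(trimethylstannyl)prop-1-ene
Conditions: Pd(PPh3)4 (2 mol %), THF, sealed tube, 65–70 °C
Reagents that add atoms: none (both reactants are numbered)
Why: Pd(0)-catalysed distannylation is a syn addition of Sn–Sn across the terminal alkyne, giving only the Z isomer as a regiodefined propene 1,2-dianion equivalent.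

**Step 4**
Reactants: 3; 6 (1.5 equiv)
Product: 7 (2E,6E,10E,13Z)-2,6,10-trimethyl-14-(trimethylstannyl)pentadeca-2,6,10,13-tetraen-1-ol
Conditions: Pd2(dba)3 (2.5 mol %), LiCl (3 equiv), DMF, rt → 40 °C
Reagents that add atoms: none
Why: Stille coupling of an allylic acetate (ligand-free Pd/LiCl); only the unhindered terminal C–Sn bond transmetalates and the bond forms at the primary allyl terminus with retention of both alkene geometries, while the internal SnMe3 and the free OH survive.

**Step 5**
Reactants: 7
Product: 8 [(2Z,5E,9E,13E)-15-bromo-6,10,14-trimethylpentadeca-2,5,9,13-tetraen-2-yl]trimethylstannane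
Conditions: MsCl, Et3N, CH2Cl2, −40 °C; then LiBr, THF, 0 °C (used at once)
Reagents that add atoms: lithium bromide, [Li+].[Br-]
Why: SN2 displacement of the allylic mesylate under non-acidic conditions avoids allylic transposition, E/Z loss and protodestannylation.

**Step 6**
Reactants: 1
Product: 9 (2E,6E)-farnesyl chloride
Conditions: MsCl, LiCl, s-collidine, DMF, 0 °C
Reagents that add atoms: lithium chloride, [Li+].[Cl-]
Why: Collington–Meyers chlorination converts primary allylic alcohols to chlorides without rearrangement or isomerisation.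

**Step 7**
Reactants: 9 (1.5 equiv); 8
Product: 10 trimethyl[(2Z,5E,9E,13E,17E,21E)-6,10,14,18,22,26-hexamethylheptacosa-2,5,9,13,17,21,25-heptaen-2-yl]stannane
Conditions: BaI2 + Li biphenylide (2 equiv), THF, rt (active Ba); 9, −78 °C, 20 min; then 8, −78 °C, 1 h
Reagents that add atoms: none
Why: Allylbarium cross-coupling; farnesylbarium is configurationally stable at −78 °C and couples α,α′ (SN2) with primary allylic bromides, giving the head-to-tail 1,5-diene with both E-alkenes intact, and the allyl anion does not exchange with a vinyl-Sn bond. Squalene by-product is inert and is removed after Step 8.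

**Step 8**
Reactants: 10; 11 dimethyl squarate (1.3 equiv)
Product: 12 (±)-4-(tert-butyldimethylsilyloxy)-2,3-dimethoxy-4-[(2Z,5E,9E,13E,17E,21E)-6,10,14,18,22,26-hexamethylheptacosa-2,5,9,13,17,21,25-heptaen-2-yl]cyclobut-2-en-1-one
Conditions: MeLi (1.05 equiv), THF, −78 °C, 45 min; cannulate into 11, THF, −78 °C; then 2,6-lutidine, TBSOTf, −78 → −30 °C
Reagents that add atoms: TBSOTf, CC(C)(C)[Si](C)(C)OS(=O)(=O)C(F)(F)F
Why: Sn→Li exchange with retention, then 1,2-addition of the vinyllithium to one of the two equivalent squarate carbonyls, so there is no regiochemical issue; the racemic quaternary carbon is erased on aromatisation, and in situ silylation blocks alkoxide-accelerated ring opening.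

**Step 9**
Reactants: 12
Product: 13 (±)-3,4-bis(tert-butyldimethylsilyloxy)-2-methoxy-4-[same heptaen-2-yl]cyclobut-2-en-1-one
Conditions: KOSiMe3 (1.2 equiv), THF, 0 °C → rt; then TBSCl (1.5 equiv), rt; filter and use crude
Reagents that add atoms: potassium trimethylsilanolate C[Si](C)(C)[O-].[K+] (supplies the C3 oxygen if addition–elimination operates); TBSCl, CC(C)(C)[Si](C)(C)Cl
Why: Proposed new method: only C3-OMe is β to the ketone (a vinylogous methyl ester), so silanolate cleaves it by addition–elimination at C3 or by SN2 at its methyl, whereas the α-enol ether C2-OMe can do neither; the resulting vinylogous carboxylate is symmetric about the C2···C4 axis, so O-silylation at either oxygen gives the same constitution. Closest known reaction types are KOSiMe3 cleavage of methyl esters and saponification of methyl tetronates and 3-alkoxycyclobutenones.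

**Step 10 (key step)**
Reactants: 13
Product: 14 2-[(all-E)-hexaprenyl]-6-methoxy-3-methyl-4,5-bis(tert-butyldimethylsilyloxy)phenol
Conditions: degassed PhMe (0.01 M), 110 °C, 2–3 h
Reagents that add atoms: none
Why: Moore rearrangement; conrotatory 4π opening with the 4-OSi donor rotating outward places the alkenyl cis to the ketene, and 6π closure (C1 to Cβ) with tautomerisation gives the arene with connectivity fixed as C1(OH)–C2(OMe)–C3(OSi)–C4(OSi)–Cα(CH3)–Cβ(hexaprenyl), while the chain alkenes are untouched at 110 °C.

**Step 11**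
Reactants: 14
Product: 15 3-demethylubiquinone-6 (2-hexaprenyl-5-hydroxy-6-methoxy-3-methyl-1,4-benzoquinone)
Conditions: TBAF/AcOH (1:1), THF, 0 °C, Ar; then Ag2O, Et2O, rt; 5 % citric acid wash
Reagents that add atoms: none
Why: Buffered fluoride removes both aryl silyl ethers and Ag2O dehydrogenates the hydroxyhydroquinone to the hydroxy-p-quinone tautomer; this avoids strong acid (polyene cyclisation) and alkaline H2O2 (Hooker-type degradation).

## Compound list
1 | (2E,6E)-farnesol | OC/C=C(\C)CC/C=C(\C)CCC=C(C)C | starting material
2 | (2E,6E)-farnesyl acetate | CC(=O)OC/C=C(\C)CC/C=C(\C)CCC=C(C)C | intermediate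
3 | (2E,6E,10E)-12-hydroxyfarnesyl acetate | CC(=O)OC/C=C(\C)CC/C=C(\C)CC/C=C(\C)CO | intermediate
4 | propyne | CC#C | starting material
5 | hexamethylditin | C[Sn](C)(C)[Sn](C)(C)C | starting material
6 | (Z)-1,2-bis(trimethylstannyl)propene | C/C([Sn](C)(C)C)=C/[Sn](C)(C)C | intermediate
7 | C18 stannyl tetraenol | C/C([Sn](C)(C)C)=C/C/C=C(\C)CC/C=C(\C)CC/C=C(\C)CO | intermediate
8 | C18 stannyl allylic bromide | C/C([Sn](C)(C)C)=C/C/C=C(\C)CC/C=C(\C)CC/C=C(\C)CBr | intermediate
9 | (2E,6E)-farnesyl chloride | ClC/C=C(\C)CC/C=C(\C)CCC=C(C)C | intermediate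
10 | C33 vinylstannane | C/C([Sn](C)(C)C)=C/C/C=C(\C)CC/C=C(\C)CC/C=C(\C)CC/C=C(\C)CC/C=C(\C)CCC=C(C)C | intermediate
11 | dimethyl squarate | COC1=C(OC)C(=O)C1=O | starting material
12 | (±)-4-alkenyl-4-OTBS-2,3-dimethoxycyclobutenone | C/C(C1(O[Si](C)(C)C(C)(C)C)C(OC)=C(OC)C1=O)=C/C/C=C(\C)CC/C=C(\C)CC/C=C(\C)CC/C=C(\C)CC/C=C(\C)CCC=C(C)C | intermediate
13 | (±)-4-alkenyl-3,4-bis(OTBS)-2-methoxycyclobutenone | C/C(C1(O[Si](C)(C)C(C)(C)C)C(O[Si](C)(C)C(C)(C)C)=C(OC)C1=O)=C/C/C=C(\C)CC/C=C(\C)CC/C=C(\C)CC/C=C(\C)CC/C=C(\C)CCC=C(C)C | intermediate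
14 | bis-TBS hydroxyhydroquinone | COc1c(O)c(C/C=C(\C)CC/C=C(\C)CC/C=C(\C)CC/C=C(\C)CC/C=C(\C)CCC=C(C)C)c(C)c(O[Si](C)(C)C(C)(C)C)c1O[Si](C)(C)C(C)(C)C | intermediate
15 | 3-demethylubiquinone-6 | COC1=C(O)C(=O)C(C)=C(C/C=C(\C)CC/C=C(\C)CC/C=C(\C)CC/C=C(\C)CC/C=C(\C)CCC=C(C)C)C1=O | target

## Summary
**Total steps:** 11.
**Longest linear sequence:** 9 (Steps 1, 2, 4, 5, 7, 8, 9, 10, 11).

**Steps most likely to fail, each with one fallback**
1. **Step 9.** The position-selective cleavage of the vinylogous methyl ester has no direct precedent on this substrate, and nucleophile-induced opening of the strained ring could compete.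
   - Fallback: move the differentiation onto the six-membered ring.
   - Trap the Step 8 alkoxide with MeOTf and rearrange to the 4-methoxyphenol.
   - Oxidise with PhI(OAc)2/MeOH to the quinone 4,4-dimethyl monoketal, in which again only C3-OMe is a vinylogous ester.
   - Hydrolyse with LiOH, then unmask the ketal on wet silica/oxalic acid.
2. **Step 7.** Allylbarium coupling in the presence of a vinylstannane and a skipped diene is untested, and homocoupling is possible.
   - Fallback: complete the chain first by Biellmann chemistry.
   - Alkylate lithiated farnesyl phenyl sulfone with the TBS ether of 12-bromofarnesol.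
   - Desulfonylate with PdCl2(dppp)/LiEt3BH, remove TBS with TBAF and acetylate.
   - Then run the Stille coupling with 6 on hexaprenyl acetate.
3. **Step 8.** The basic vinyllithium sits next to a doubly allylic CH2, and the internal Sn–Li exchange may be slow.
   - Fallback: switch to the alkynyl Moore–Liebeskind variant.
   - Add the much less basic lithium acetylide of hexaprenylacetylene (hexaprenyl bromide + ethynylMgBr/CuI) to 11. The OH/OMe regiochemical logic is unchanged.
   - Cleave C3-OMe as in Step 9, then thermolyse the 4-O-SnBu3 derivative to the 5-stannylquinone.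
   - Install the ring CH3 by Pd/Cu Stille coupling with MeI.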